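**Late slowness.** The alpha run, which is this same flask followed so far, barely moves at the end: from 4.00 d to 6.00 d the isomer of the product gains 2.4 percentage points, with a scatter of 1 point per reading, after reaching 49.5% in the first 0.333 d.

- alpha: starting complex 1.6 M; incoming ligand 2.4 M; the very flask that is asked about, followed so far
- flask: starting complex 1.6 M; incoming ligand 2.40 M; time 15 d

alpha run (percent of the starting complex charged)

| time / d | complex with one exchanged / % | isomer of the product / % |
|---|---|---|
| 0.333 | 4.6 | 49.5 |
| 0.833 | 5.5 | 73.6 |
| 1.67 | 2.8 | 82.4 |
| 2.50 | 2.8 | 87.5 |
| 4.00 | 1.3 | 87.7 |
| 5.00 | 1.4 | 89.3 |
| 6.00 | 2.5 | 90.1 |

(scatter of a reading: 1 percentage point)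

- why nothing more happens at 15 d, or that something still does (forward and back rates have come level / it is still moving / all of the starting complex has reacted / the incoming ligand has run out first)
- the complex with one exchanged standing at 15 d, as a percentage of the starting complex charged
- the isomer of the product standing at 15 d, as a percentage of the starting complex charged

- the reaction counts as stopped when no species that holds the starting complex changes by six tenths of a point or more over the second half of the time

**The contradiction.** The incoming ligand was charged at 1.50 per starting complex, enough for one exchange on every complex. Yet the conversion x, the complex with one exchanged plus the isomer of the product, averages 90.8% over the last 3 readings.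

**Closed form.** A stall with both reactants apparently present points to a way back. Suppose each complex makes one exchange and frees one leaving ligand. The forward rate then follows remaining complex times remaining ligand, and the back rate follows the square of the amount converted. The two are level at one value of the apparent equilibrium constant K, converted complex times leaving ligand over remaining complex times remaining ligand. Read from the alpha run, K = 15.1, a reading with the scatter of x. This reckoning, apart from the forecast, puts the flask near x at 15 d.

**The forecast.** It says forward and back rates have come level, with 2.1% complex with one exchanged and 90% isomer of the product, since conversion “looks like reversible equilibrium”. Its sum lies 1.3 points above x.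

**The result.** At 15 d the flask gives: forward and back rates have come level, with 2.81% complex with one exchanged and 88.4% isomer of the product. The remainder is shared among 4.01% starting complex, 3.28% complex with two exchanged and 1.49% complex with three exchanged. K treats that whole remainder as unconverted and counts one leaving ligand per converted complex, 1.46 M against the 1.64 M in this flask; these two results give K = 16.1.

    starting complex + incoming ligand ⇌ leaving ligand + complex with one exchanged (K = 1.50, k = 0.112 L mol⁻¹ h⁻¹)
    complex with one exchanged + incoming ligand ⇌ leaving ligand + complex with two exchanged (K = 2.50, k = 0.124 L mol⁻¹ h⁻¹)
    complex with two exchanged + incoming ligand ⇌ leaving ligand + complex with three exchanged (K = 0.971, k = 0.561 L mol⁻¹ h⁻¹)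
    complex with one exchanged ⇌ isomer of the product (K = 31.5, k = 0.700 h⁻¹)

**Second flask.** For a neighbour flask charged with 0.60 M incoming ligand, starting complex and time held, the value of K read from the alpha run gives a quadratic in the conversion, with the root 36.1%. That flask computes to 35.8% isomer of the product and 1.14% complex with one exchanged, and the incoming ligand, the limiting reagent there, stands at 1.2% of its charge.

(The readings were generated by integration from invented constants, noise included.)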